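## Retrosynthetic overview

- Locants are those of tetrahydro-1H,3H-furo[3,4-c]furan: C1 (phenolic aryl), O2, C3, C3a, C4 (trimethoxyphenyl), O5, C6, C6a. The phenol is carried as a TIPS ether and freed last.
- Key disconnection: the bond from C4 to the ipso carbon of the 3,4,5-trimethoxyphenyl ring, made in the same operation as the C3–C3a bond. A MOM ether on the C1 oxygen is ionised to a CH2=O2(+) ion, a tethered 2,3-dihydrofuran closes the O2 ring, and the resulting C4=O5(+) ion takes the aryl group from potassium (3,4,5-trimethoxyphenyl)trifluoroborate on its convex face.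
- Enabling feature: C4 is benzylic and bonded to ring oxygen O5, so it is an acetal-level (latent oxocarbenium) carbon. Its neighbour C3a is therefore the β-carbon of an O5–C4=C3a enol ether, and C3 is a formaldehyde-level CH2 on O2, one bond from C3a.
- The dihydrofuran (O5 ring) comes from a lactol made by oxidative cleavage of an allyl group beside a primary alcohol. C1 and C6a are set by an Evans syn-aldol of an N-pent-4-enoyl oxazolidinone with TIPS-protected 3-hydroxy-4,5-dimethoxybenzaldehyde.
- Ring order: O5 ring first (as 2,3-dihydrofuran), then the O2 ring and the C4 aryl group together in the key step, which also sets C3a and C4.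

Key step: step 9

Remark: Ar = 3,4-dimethoxy-5-(triisopropylsilyloxy)phenyl; Ar′ = 3,4,5-trimethoxyphenyl. Compounds 1, 3, 4 and 17 are assumed to be commercial; the target is the exo,exo (1S,3aR,4S,6aR) isomer.

## Route

Step 1
Reactants: 1 3-hydroxy-4,5-dimethoxybenzaldehyde
Product: 2 3,4-dimethoxy-5-(triisopropylsilyloxy)benzaldehyde
Conditions: TIPSCl, imidazole, DMF, rt
Reagents that add atoms: triisopropylsilyl chloride CC(C)[Si](Cl)(C(C)C)C(C)C
Why: Silylation of the phenol under imidazole catalysis; the TIPS ether should survive boron enolates, hydride, amine bases and brief BF3 exposure and is removable with fluoride.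

Step 2
Reactants: 3 (S)-4-benzyloxazolidin-2-one; 4 pent-4-enoyl chloride
Product: 5 (S)-4-benzyl-3-(pent-4-enoyl)oxazolidin-2-one
Conditions: Et3N, DMAP (cat.), CH2Cl2, 0 °C → rt
Reagents that add atoms: none
Why: DMAP-catalysed N-acylation of the oxazolidinone with the acid chloride, the standard preparation of an Evans imide.

Step 3
Reactants: 5 (S)-4-benzyl-3-(pent-4-enoyl)oxazolidin-2-one; 2 3,4-dimethoxy-5-(triisopropylsilyloxy)benzaldehyde
Product: 8 (S)-4-benzyl-3-{(S)-2-[(S)-Ar(hydroxy)methyl]pent-4-enoyl}oxazolidin-2-one, via Z-boron enolate 6 (not isolated), via boron aldolate 7 (not isolated)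
Conditions: Bu2BOTf, iPr2NEt, CH2Cl2, 0 °C; then 2, −78 → 0 °C; then pH 7 buffer, MeOH, 30% H2O2, 0 °C
Reagents that add atoms: none
Why: Evans syn-aldol reaction: the (Z)-boron enolate reacts through a closed Zimmerman–Traxler chair with the benzyl group of the auxiliary shielding one enolate face, which sets the carbinol carbon (future C1, S) and the α-carbon (future C6a, S in the imide) as the 2S,3S syn pair.

Step 4
Reactants: 8 (S)-4-benzyl-3-{(S)-2-[(S)-Ar(hydroxy)methyl]pent-4-enoyl}oxazolidin-2-one
Product: 9 (S)-4-benzyl-3-{(S)-2-[(S)-Ar(methoxymethoxy)methyl]pent-4-enoyl}oxazolidin-2-one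
Conditions: MOMCl, iPr2NEt, Bu4NI (cat.), CH2Cl2, 0 → 40 °C
Reagents that add atoms: chloromethyl methyl ether COCCl
Why: Amine-mediated O-alkylation of the secondary benzylic alcohol (MOM ether formation) installs the formaldehyde-level carbon that becomes C3; no stereocentre is touched.

Step 5
Reactants: 9 (S)-4-benzyl-3-{(S)-2-[(S)-Ar(methoxymethoxy)methyl]pent-4-enoyl}oxazolidin-2-one
Product: 11 (R)-2-[(S)-Ar(methoxymethoxy)methyl]pent-4-en-1-ol, via aldehyde 10 (not isolated)
Conditions: LiBH4, MeOH (1.1 equiv), THF, 0 °C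
Reagents that add atoms: none
Why: Reductive cleavage of the N-acyl oxazolidinone with lithium borohydride gives the primary alcohol (future O5–C6) and returns the auxiliary without epimerising the α-centre.

Step 6
Reactants: 11 (R)-2-[(S)-Ar(methoxymethoxy)methyl]pent-4-en-1-ol
Product: 14 (4R)-4-[(S)-Ar(methoxymethoxy)methyl]tetrahydrofuran-2-ol (mixture of anomers), via triol 12 (not isolated), via hydroxy aldehyde 13 (not isolated)
Conditions: OsO4 (2 mol%), NaIO4, 2,6-lutidine, dioxane/H2O, rt
Reagents that add atoms: osmium tetroxide O=[Os](=O)(=O)=O (catalytic oxygen carrier, gives the lactol oxygen); sodium periodate [Na+].[O-]I(=O)(=O)=O (re-oxidises osmium, net oxygen source)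
Why: Lemieux–Johnson oxidation (catalytic dihydroxylation, then periodate glycol cleavage) shortens the allyl group to an aldehyde that the primary alcohol captures at once as the five-membered lactol; the MOM-protected benzylic oxygen cannot compete.

Step 7
Reactants: 14 (4R)-4-[(S)-Ar(methoxymethoxy)methyl]tetrahydrofuran-2-ol
Product: 16 (R)-3-[(S)-Ar(methoxymethoxy)methyl]-2,3-dihydrofuran, via anomeric mesylate 15 (not isolated)
Conditions: MsCl, Et3N (excess), CH2Cl2, −40 °C → reflux; chromatography on Et3N-deactivated silica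
Reagents that add atoms: none
Why: Anomeric mesylation followed by amine-induced elimination of methanesulfonic acid (the standard lactol-to-glycal dehydration) gives the enol ether; the basic medium leaves the MOM group and the stereocentres untouched.

Step 8
Reactants: 17 (3,4,5-trimethoxyphenyl)boronic acid
Product: 18 potassium trifluoro(3,4,5-trimethoxyphenyl)borate
Conditions: KHF2, MeOH/H2O, rt
Reagents that add atoms: potassium hydrogen difluoride F.[F-].[K+]
Why: Fluoride exchange of a boronic acid with KHF2 (standard trifluoroborate formation) gives a stable, weighable aryl donor.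

Step 9
Reactants: 16 (R)-3-[(S)-Ar(methoxymethoxy)methyl]-2,3-dihydrofuran; 18 potassium trifluoro(3,4,5-trimethoxyphenyl)borate
Product: 22 triisopropylsilyl ether of the target [(1S,3aR,4S,6aR)-1-Ar-4-Ar′-tetrahydro-1H,3H-furo[3,4-c]furan], via methyleneoxonium ion 19 (not isolated), via bicyclic oxocarbenium ion 20 (not isolated), via bicyclic methyl acetal 21 (not isolated)
Conditions: TMSOTf (10 mol%), 2,6-di-tert-butyl-4-methylpyridine (20 mol%), CH2Cl2, −78 °C; then 18 (2 equiv), BF3·OEt2 (3 equiv), MeCN, −40 → 0 °C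
Reagents that add atoms: none
Why: Proposed new method: catalytic TMSOTf should take the terminal methoxy group off the MOM ether to give the CH2=O2(+) ion 19, whose carbon (C3) is attacked by the β-carbon of the enol ether (C3a) in a Prins-type closure of the O2 ring, and the C4=O5(+) ion 20 so formed rests as methyl acetal 21 until BF3·OEt2 and the aryldifluoroborane released from 18 re-ionise it and the aryl group moves from boron to C4 through its ipso carbon. The closest known reaction types are the Lewis-acid cyclisation of acetals tethered to 2,3-dihydrofurans, which gives furofuran methyl acetals, and the BF3-promoted coupling of acetal-derived oxocarbenium ions with potassium aryltrifluoroborates; their merger in one flask, the MOM ether as oxonium source and aryl transfer to this bicyclic ion are the untested parts. The O2 ring closes in a 5-(enol-exo)-endo-trig mode onto the oxonium carbon, the mode through which the known dihydrofuran–acetal cyclisations run. C3a is controlled by C6a, because the three-atom tether can reach only the face of the dihydrofuran that carries it, so the ring fusion must be cis; C4 is controlled by the folded cis-fused bicycle, whose convex face (anti to the O2 ring) is the only open approach, which places the aryl group exo and cis to H3a, while the C1 aryl group is exo because of the syn-aldol configuration already present. The step needs ring closure to outrun aryl transfer to 19 and needs ionisation at the methoxy end of the MOM group: the first is secured by adding 18 only after 21 has formed and by the far higher nucleophilicity of the enol ether compared with the arene ortho carbons, the second by silylation at the less hindered methoxy oxygen. The hindered pyridine removes adventitious acid so that the enol ether is not protonated before it cyclises.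

Step 10
Reactants: 22 triisopropylsilyl ether of the target
Product: 23 5-[(1S,3aR,4S,6aR)-4-(3,4,5-trimethoxyphenyl)tetrahydro-1H,3H-furo[3,4-c]furan-1-yl]-2,3-dimethoxyphenol (CNP0181235.1)
Conditions: TBAF, AcOH, THF, 0 °C
Reagents that add atoms: none
Why: Fluoride-mediated desilylation of the aryl silyl ether, buffered with acetic acid so the phenoxide is protonated at once; the ring ethers and all four stereocentres are not touched.

## Compound list

1 | 3-hydroxy-4,5-dimethoxybenzaldehyde | COc1cc(C=O)cc(O)c1OC | starting material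
2 | 3,4-dimethoxy-5-(triisopropylsilyloxy)benzaldehyde | COc1cc(C=O)cc(O[Si](C(C)C)(C(C)C)C(C)C)c1OC | intermediate
3 | (S)-4-benzyloxazolidin-2-one | O=C1N[C@@H](Cc2ccccc2)CO1 | starting material
4 | pent-4-enoyl chloride | C=CCCC(Cl)=O | starting material
5 | (S)-4-benzyl-3-(pent-4-enoyl)oxazolidin-2-one | C=CCCC(=O)N1[C@@H](Cc2ccccc2)COC1=O | intermediate
6 | (Z)-di-n-butylboron enolate of 5 | C=CC/C=C(\OB(CCCC)CCCC)N1[C@@H](Cc2ccccc2)COC1=O | intermediate (not isolated)
7 | di-n-butylboron aldolate of 8 | C=CC[C@H](C(=O)N1[C@@H](Cc2ccccc2)COC1=O)[C@H](OB(CCCC)CCCC)c1cc(OC)c(OC)c(O[Si](C(C)C)(C(C)C)C(C)C)c1 | intermediate (not isolated)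
8 | (S)-4-benzyl-3-{(S)-2-[(S)-Ar(hydroxy)methyl]pent-4-enoyl}oxazolidin-2-one (2S,3S syn-aldol) | C=CC[C@H](C(=O)N1[C@@H](Cc2ccccc2)COC1=O)[C@H](O)c1cc(OC)c(OC)c(O[Si](C(C)C)(C(C)C)C(C)C)c1 | intermediate
9 | (S)-4-benzyl-3-{(S)-2-[(S)-Ar(methoxymethoxy)methyl]pent-4-enoyl}oxazolidin-2-one | C=CC[C@H](C(=O)N1[C@@H](Cc2ccccc2)COC1=O)[C@H](OCOC)c1cc(OC)c(OC)c(O[Si](C(C)C)(C(C)C)C(C)C)c1 | intermediate
10 | (S)-2-[(S)-Ar(methoxymethoxy)methyl]pent-4-enal | C=CC[C@H](C=O)[C@H](OCOC)c1cc(OC)c(OC)c(O[Si](C(C)C)(C(C)C)C(C)C)c1 | intermediate (not isolated)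
11 | (R)-2-[(S)-Ar(methoxymethoxy)methyl]pent-4-en-1-ol | C=CC[C@H](CO)[C@H](OCOC)c1cc(OC)c(OC)c(O[Si](C(C)C)(C(C)C)C(C)C)c1 | intermediate
12 | (4R,5S)-5-Ar-4-(hydroxymethyl)-5-(methoxymethoxy)pentane-1,2-diol (both C2 epimers) | OCC(O)C[C@H](CO)[C@H](OCOC)c1cc(OC)c(OC)c(O[Si](C(C)C)(C(C)C)C(C)C)c1 | intermediate (not isolated)
13 | (3R,4S)-4-Ar-3-(hydroxymethyl)-4-(methoxymethoxy)butanal | O=CC[C@H](CO)[C@H](OCOC)c1cc(OC)c(OC)c(O[Si](C(C)C)(C(C)C)C(C)C)c1 | intermediate (not isolated)
14 | (4R)-4-[(S)-Ar(methoxymethoxy)methyl]tetrahydrofuran-2-ol (anomers) | OC1C[C@H](CO1)[C@H](OCOC)c1cc(OC)c(OC)c(O[Si](C(C)C)(C(C)C)C(C)C)c1 | intermediate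
15 | (4R)-4-[(S)-Ar(methoxymethoxy)methyl]tetrahydrofuran-2-yl methanesulfonate | CS(=O)(=O)OC1C[C@H](CO1)[C@H](OCOC)c1cc(OC)c(OC)c(O[Si](C(C)C)(C(C)C)C(C)C)c1 | intermediate (not isolated)
16 | (R)-3-[(S)-Ar(methoxymethoxy)methyl]-2,3-dihydrofuran | C1=C[C@H](CO1)[C@H](OCOC)c1cc(OC)c(OC)c(O[Si](C(C)C)(C(C)C)C(C)C)c1 | intermediate
17 | (3,4,5-trimethoxyphenyl)boronic acid | COc1cc(cc(OC)c1OC)B(O)O | starting material
18 | potassium trifluoro(3,4,5-trimethoxyphenyl)borate | COc1cc(cc(OC)c1OC)[B-](F)(F)F.[K+] | intermediate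
19 | methyleneoxonium ion from 16 (CH2=O(+) on the benzylic oxygen; triflate counter-ion) | C1=C[C@H](CO1)[C@H]([O+]=C)c1cc(OC)c(OC)c(O[Si](C(C)C)(C(C)C)C(C)C)c1 | intermediate (not isolated)
20 | cis-fused bicyclic oxocarbenium ion (C4=O5(+), 1-Ar exo) | COc1cc([C@H]2OC[C@H]3[C@@H]2C[O+]=C3)cc(O[Si](C(C)C)(C(C)C)C(C)C)c1OC | intermediate (not isolated)
21 | (1S,3aR,4S,6aR)-1-Ar-4-methoxytetrahydro-1H,3H-furo[3,4-c]furan (exo-methoxy acetal drawn; either anomer serves) | COc1cc([C@H]2OC[C@H]3[C@@H]2CO[C@@H]3OC)cc(O[Si](C(C)C)(C(C)C)C(C)C)c1OC | intermediate (not isolated)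
22 | {5-[(1S,3aR,4S,6aR)-4-(3,4,5-trimethoxyphenyl)tetrahydro-1H,3H-furo[3,4-c]furan-1-yl]-2,3-dimethoxyphenoxy}triisopropylsilane | COc1cc([C@H]2OC[C@H]3[C@@H]2CO[C@@H]3c2cc(OC)c(OC)c(OC)c2)cc(O[Si](C(C)C)(C(C)C)C(C)C)c1OC | intermediate
23 | 5-[(1S,3aR,4S,6aR)-4-(3,4,5-trimethoxyphenyl)tetrahydro-1H,3H-furo[3,4-c]furan-1-yl]-2,3-dimethoxyphenol | COc1cc([C@H]2OC[C@H]3[C@@H]2CO[C@@H]3c2cc(OC)c(OC)c(OC)c2)cc(O)c1OC | target

## Step count

Total steps: 10. Longest linear sequence: 8 steps (steps 1, 3, 4, 5, 6, 7, 9, 10).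

## Steps most likely to fail

**1. Step 9 (proposed new method).**
- What may go wrong: aryl transfer to the first oxonium ion before ring closure; ionisation at the wrong oxygen of the MOM group followed by intermolecular alkylation of the enol ether; protonation of the enol ether; sluggish boron-to-carbon transfer of this only moderately electron-rich aryl group; leakage of facial selectivity at C4; acid-induced opening of the benzylic ethers with epimerisation.
- Fallback (known chemistry), from 16 back to 22: 16 is cyclised alone with catalytic TMSOTf (CH2Cl2, −78 °C) and the bicyclic methyl acetal 21 is isolated. Mild hydrolysis (AcOH/H2O/THF) should give the bicyclic lactol F1. Commercial 3,4,5-trimethoxyphenylmagnesium bromide (excess, THF, 0 °C) adds to its open hydroxy-aldehyde form, making the same C4–aryl bond and giving the diol F2 as a mixture of carbinol epimers. Acid-catalysed dehydrative cycloetherification (CSA cat., CH2Cl2, 0 °C) then closes the O5 ring through the benzylic cation; both epimers converge and the primary alcohol should add so that the aryl group ends up exo, giving 22.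

**2. Step 7.**
- What may go wrong: the anomeric sulfonate is captured internally by the MOM oxygen or substituted by chloride instead of eliminating; the acid-labile enol ether hydrolyses or oligomerises during isolation.
- Fallback, from 14 back to 16: the lactol is converted under neutral conditions (PhSSPh, Bu3P, pyridine) into the phenyl thioacetal F3. Oxidation (mCPBA, CH2Cl2, −78 °C) gives the sulfoxide F4. Thermal syn-elimination of benzenesulfenic acid (toluene, iPr2NEt, 90 °C) gives 16; only the ring CH2 offers β-hydrogens, so the double bond can form only at the required position.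

**3. Step 4.**
- What may go wrong: slow alkylation of the hindered benzylic alcohol lets base-induced retro-aldol cleavage or E1cB loss of the β-oxygen compete.
- Fallback, from 8 back to 9: base-free Pummerer-type thioacetalisation (DMSO, Ac2O, AcOH, rt) gives the methylthiomethyl ether F5. S-Methylation (MeI, NaHCO3, MeOH, 40 °C) gives the sulfonium salt F6, which ionises and is captured by methanol to give the MOM ether 9.

## Further compounds

F1 | step 9 | (1S,3aR,6aR)-1-Ar-tetrahydro-1H,3H-furo[3,4-c]furan-4-ol (bicyclic lactol, anomers) | COc1cc([C@H]2OC[C@H]3[C@@H]2COC3O)cc(O[Si](C(C)C)(C(C)C)C(C)C)c1OC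
F2 | step 9 | {(2S,3R,4R)-2-Ar-4-[hydroxy(3,4,5-trimethoxyphenyl)methyl]tetrahydrofuran-3-yl}methanol (carbinol epimers) | COc1cc([C@H]2OC[C@H](C(O)c3cc(OC)c(OC)c(OC)c3)[C@@H]2CO)cc(O[Si](C(C)C)(C(C)C)C(C)C)c1OC
F3 | step 7 | (4R)-4-[(S)-Ar(methoxymethoxy)methyl]-2-(phenylthio)tetrahydrofuran | c1ccc(cc1)SC1C[C@H](CO1)[C@H](OCOC)c1cc(OC)c(OC)c(O[Si](C(C)C)(C(C)C)C(C)C)c1
F4 | step 7 | (4R)-4-[(S)-Ar(methoxymethoxy)methyl]-2-(phenylsulfinyl)tetrahydrofuran | O=S(c1ccccc1)C1C[C@H](CO1)[C@H](OCOC)c1cc(OC)c(OC)c(O[Si](C(C)C)(C(C)C)C(C)C)c1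
F5 | step 4 | (S)-4-benzyl-3-{(S)-2-[(S)-Ar(methylthiomethoxy)methyl]pent-4-enoyl}oxazolidin-2-one | C=CC[C@H](C(=O)N1[C@@H](Cc2ccccc2)COC1=O)[C@H](OCSC)c1cc(OC)c(OC)c(O[Si](C(C)C)(C(C)C)C(C)C)c1
F6 | step 4 | dimethylsulfonium iodide derived from F5 (not isolated) | C=CC[C@H](C(=O)N1[C@@H](Cc2ccccc2)COC1=O)[C@H](OC[S+](C)C)c1cc(OC)c(OC)c(O[Si](C(C)C)(C(C)C)C(C)C)c1.[I-]
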